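The readings are simulated with made-up constants.

- At early times I treat this flask as one step: Xa + Xb gives Xp over the catalyst Xc, first order in each partner at a fixed c(Xc). Xa is the limiting reagent. I want what Wednesday's dilute charge makes by 25 min.

| flask | Xa | Xb | Xc | time |
|---|---|---|---|---|
| Tuesday's | 0.100 M | 0.110 M | 0.0100 M |  |
| Friday's | 0.100 M | 0.110 M | 0.0150 M |  |
| Wednesday's | 0.0330 M | 0.0360 M | 0.0100 M | 25 min |

| run | time / min | [Xp] / M |
|---|---|---|
| Tuesday's run | 1.9 | 0.0072 |
| Tuesday's run | 5.8 | 0.0198 |
| Tuesday's run | 11 | 0.0293 |
| Tuesday's run | 17 | 0.0379 |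
| Tuesday's run | 25 | 0.0417 |
| Friday's run | 1.9 | 0.0130 |
| Friday's run | 5.8 | 0.0301 |
| Friday's run | 11 | 0.0436 |
| Friday's run | 17 | 0.0510 |
| Friday's run | 25 | 0.0569 |

(readings scatter by 0.001 M)

- Overall: Xa + Xb -> Xp, with Xc as catalyst.
- Constant volume, constant temperature.
- Bound and free are read together.
- "The second partner" is Xb.
- An order is taken over about fifteen percent of the charge, up and down.

- apparent order in [Xc] of the starting rate, round the charge of the Tuesday's run (the rate where two percent of its Xa have turned into Xp)
- Xp in the Wednesday's run at 25 min, as a share of the Xa charged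

- I carry one quantity, the catalyst clock: the second-order constant summed over the elapsed time, obtained from a reading as the natural logarithm of c(Xa)start·c(Xb)/(c(Xb)start·c(Xa)), divided by the charge difference of Xb over Xa. Tuesday's run at 25 min reads 6.30 L mol⁻¹. I assume that a clock read on one charge carries over to another at the same c(Xc) and time.
- With the main step alone, Tuesday's first reading gives a constant of 0.370 L mol⁻¹ min⁻¹, a rough figure given the scatter. Held steady, that is a clock of 9.25 L mol⁻¹ at 25 min, so Wednesday's share of Xa would be 25.2 %.
- Next I add fading. The clock that Tuesday's run actually read is lower than the steady one, and putting it into the same logarithm brings Wednesday down to 18.6 %.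
- Then I add the catalyst level. Friday's clock at 25 min is 11.3 L mol⁻¹, which gives a clock exponent in c(Xc) of 1.45 over the whole run. But Wednesday has Tuesday's c(Xc), so my share stays where it was.
- The forecast gives an order of 1.35 (range 1 to 1.7) and a share of 22 % (range 16 % to 35 %), reading the fall as “catalyst decay rather than product inhibition”. Its share is higher than mine.
- The flask gives an order of 1.1 and a share of 21.0 %.

    2 Xc ⇌ Xc2, settled at all times (916.0 L mol⁻¹)
    Xc2 + Xa + Xb → Xp + Xc2 (157.8 L² mol⁻² min⁻¹)
    2 Xa ⇌ Xa2, settled at all times (3.500 L mol⁻¹)
    Xc → Q (0.1962 min⁻¹)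

- Read backwards through the same logarithm, Wednesday's 21.0 % is a clock of 7.29 L mol⁻¹, higher than Tuesday's 6.30 L mol⁻¹. The same Wednesday flask without the step Xc → Q ends at 33.1 %, which is a longer clock of 13.5 L mol⁻¹. Because of the reaction of Xc to Q, Wednesday's share at 25 min is lower by 12 percentage points.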